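**Strategy**

Everything rests on closing the dihydropyran ring of the chroman at its C2–C3 bond, between the gem-dimethyl carbon on ring oxygen O1 and the carbinol carbon. The key step exploits the O1–C2–C3–O array: C2 is a latent oxocarbenium carbon (aryl isopropenyl ether) and C3 a latent acyl anion (arylacetaldehyde). A carbene-catalysed intramolecular hydroacylation joins them in one operation, creating the ring, the quaternary C2 and a C3 ketone, which a CBS reduction then converts into the (R)-alcohol. The precursor is an open-chain 2-arylacetaldehyde whose neighbouring phenol oxygen carries a prop-1-en-2-yl group. The pyranone is attached last through the methylene bridge.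

Key step: step 7

Remark on the chemistry: by CIP analysis the carbinol carbon C3 of the chroman is (R); it is set in step 8 and is not touched afterwards.

**Route**

Step 1
Reactants: 1 1-(2,4,6-trihydroxyphenyl)ethanone
Product: 2 1-[4-(allyloxy)-2,6-dihydroxyphenyl]ethanone
Conditions: allyl bromide (1.0 equiv), K2CO3 (1.05 equiv), acetone, 56 °C
Reagents that add atoms: allyl bromide, C=CCBr
Why: Williamson etherification should take place at the 4-OH, which is para to the acetyl group, the most acidic and not hydrogen-bonded, while the two ortho-OH groups are tied to the carbonyl; minor 2-O-allyl and bis-allyl ethers are removed by chromatography.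

Step 2
Reactants: 2 1-[4-(allyloxy)-2,6-dihydroxyphenyl]ethanone
Product: 3 1-[4-(allyloxy)-2,6-bis(benzyloxy)phenyl]ethanone
Conditions: benzyl bromide (2.5 equiv), K2CO3 (3 equiv), DMF, 70 °C
Reagents that add atoms: benzyl bromide, BrCc1ccccc1
Why: Williamson etherification under forcing conditions should alkylate both chelated phenols, giving benzyl ethers that keep the later aldehyde from closing to a hemiacetal on this side and that fall off by hydrogenolysis.

Step 3
Reactants: 3 1-[4-(allyloxy)-2,6-bis(benzyloxy)phenyl]ethanone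
Product: 4 1-[3-allyl-2,6-bis(benzyloxy)-4-hydroxyphenyl]ethanone
Conditions: N,N-diethylaniline, 190 °C
Reagents that add atoms: none
Why: The aromatic Claisen rearrangement ([3,3]-sigmatropic shift, then tautomerisation) should move the allyl group to one of the two equivalent ortho carbons and free the 4-OH again.

Step 4
Reactants: 4 1-[3-allyl-2,6-bis(benzyloxy)-4-hydroxyphenyl]ethanone
Product: 6 1-[2,6-bis(benzyloxy)-4-hydroxy-3-(2-hydroxyethyl)phenyl]ethanone, via arylacetaldehyde 5 (not isolated)
Conditions: O3, CH2Cl2/MeOH (4:1), Sudan Red 7B as indicator, −78 °C; then NaBH4, −78 to 0 °C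
Reagents that add atoms: ozone, [O-][O+]=O
Why: Ozonolysis of the terminal alkene with reductive work-up should give the primary alcohol, because the aldehyde (masked as a cyclic hemiacetal with the 4-OH) is reduced much faster than the acetyl group shielded by two ortho benzyloxy groups.

Step 5
Reactants: 6 1-[2,6-bis(benzyloxy)-4-hydroxy-3-(2-hydroxyethyl)phenyl]ethanone
Product: 7 1-[2,6-bis(benzyloxy)-3-(2-hydroxyethyl)-4-(prop-1-en-2-yloxy)phenyl]ethanone
Conditions: isopropenylboronic acid pinacol ester (2 equiv), Cu(OAc)2 (0.3 equiv), pyridine (3 equiv), 4 Å molecular sieves, O2 (1 atm), CH2Cl2, 25 °C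
Reagents that add atoms: isopropenylboronic acid pinacol ester, CC(=C)B1OC(C)(C)C(C)(C)O1
Why: The Chan–Lam oxidative C–O coupling should alkenylate the phenol in preference to the far less reactive primary alcohol and tolerates the ketone.

Step 6
Reactants: 7 1-[2,6-bis(benzyloxy)-3-(2-hydroxyethyl)-4-(prop-1-en-2-yloxy)phenyl]ethanone
Product: 8 2-[3-acetyl-2,4-bis(benzyloxy)-6-(prop-1-en-2-yloxy)phenyl]acetaldehyde
Conditions: Dess–Martin periodinane (1.3 equiv), pyridine (3 equiv), CH2Cl2, 0 to 25 °C
Reagents that add atoms: none
Why: The pyridine-buffered Dess–Martin oxidation should stop at the aldehyde and spare the acid-labile enol ether; with the 4-oxygen capped no hemiacetal can form, and the aldehyde is used at once.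

Step 7
Reactants: 8 2-[3-acetyl-2,4-bis(benzyloxy)-6-(prop-1-en-2-yloxy)phenyl]acetaldehyde
Product: 9 6-acetyl-5,7-bis(benzyloxy)-2,2-dimethylchroman-3-one
Conditions: 2-mesityl-6,7-dihydro-5H-pyrrolo[2,1-c][1,2,4]triazol-2-ium chloride (20 mol %), DBU (20 mol %), 1,4-dioxane (0.02 M), 80 °C, argon
Reagents that add atoms: none
Why: The carbene adds to the aldehyde to give the Breslow intermediate, whose nucleophilic carbon (C3) attacks the oxygen-bearing carbon (C2) of the isopropenyl ether while its O–H proton passes to the terminal CH2, either in a concerted five-membered ene-like transition state or stepwise through the oxocarbenium ion; collapse of the tetrahedral alkoxide releases the carbene and the ketone. The closest known reaction type is the N-heterocyclic-carbene-catalysed intramolecular hydroacylation of O-allyl and O-vinyl salicylaldehydes to chromanones and benzofuranones; the enolisable arylacetaldehyde is the stretch here. The dihydropyran ring closes in the 6-exo-trig mode, the former alkene CH2 ending as the second methyl group on C2. No stereocentre is formed, since C2 becomes a gem-dimethyl carbon and C3 a carbonyl carbon; the C3 configuration is set in step 8. The step needs Markovnikov regioselectivity, secured by the enol ether polarisation (C2 is the oxocarbenium carbon) and the 6-exo over 7-endo preference. It also needs chemoselection against aldol and benzoin self-condensation, favoured by intramolecularity, high dilution and a base loading no higher than the precatalyst loading; the acetyl ketone cannot be reached because a crossed benzoin would need a meta-bridged ring.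

Step 8
Reactants: 9 6-acetyl-5,7-bis(benzyloxy)-2,2-dimethylchroman-3-one
Product: 10 1-[(3R)-5,7-bis(benzyloxy)-3-hydroxy-2,2-dimethylchroman-6-yl]ethanone
Conditions: (S)-2-methyl-CBS-oxazaborolidine (20 mol %), BH3·SMe2 (0.7 equiv), THF, −20 °C; MeOH quench
Reagents that add atoms: none
Why: The Corey–Bakshi–Shibata reduction should deliver hydride to the face set by the catalyst, with the quaternary C2 as the large and the C4 methylene as the small substituent, so that the (S)-catalyst gives the (3R)-alcohol by analogy with tert-alkyl methyl ketones; the acetyl ketone, flanked by two ortho benzyloxy groups, should react much more slowly.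

Step 9
Reactants: 10 1-[(3R)-5,7-bis(benzyloxy)-3-hydroxy-2,2-dimethylchroman-6-yl]ethanone
Product: 11 1-[(3R)-3,5,7-trihydroxy-2,2-dimethylchroman-6-yl]ethanone
Conditions: H2 (1 atm), 10% Pd/C, EtOAc/EtOH, 25 °C
Reagents that add atoms: none
Why: Catalytic hydrogenolysis should cleave both benzyl ethers and leave the chelated aryl ketone, the secondary alcohol and the chroman ether untouched.

Step 10
Reactants: 12 methyl 3-oxopentanoate
Product: 13 methyl 4-methyl-3,5-dioxoheptanoate
Conditions: LDA (2.2 equiv), THF, −78 to 0 °C; then N-methoxy-N-methylpropanamide (1.0 equiv), −78 to 0 °C; 1 M HCl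
Reagents that add atoms: N-methoxy-N-methylpropanamide, CCC(=O)N(C)OC
Why: The Weiler dianion of the β-keto ester should be acylated at its more reactive γ-carbon, and the stable Weinreb tetrahedral intermediate prevents proton quench of the dianion by the product.

Step 11
Reactants: 13 methyl 4-methyl-3,5-dioxoheptanoate
Product: 14 6-ethyl-4-hydroxy-5-methyl-2H-pyran-2-one
Conditions: DBU (1.5 equiv), toluene, 110 °C; then 1 M HCl
Reagents that add atoms: none
Why: Base-mediated lactonisation (enol oxygen of the C5 ketone onto the ester, loss of methanol) is the standard closure of 3,5-dioxo esters to 4-hydroxy-2-pyranones.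

Step 12
Reactants: 14 6-ethyl-4-hydroxy-5-methyl-2H-pyran-2-one; 11 1-[(3R)-3,5,7-trihydroxy-2,2-dimethylchroman-6-yl]ethanone
Product: 17 3-{[(3R)-6-acetyl-3,5,7-trihydroxy-2,2-dimethylchroman-8-yl]methyl}-6-ethyl-4-hydroxy-5-methyl-2H-pyran-2-one, via Mannich base 15 (not isolated), via methylidenepyrandione 16 (not isolated)
Conditions: 14, Eschenmoser's salt (1.0 equiv), MeCN, 25 °C; then 11 (1.0 equiv), 70 °C
Reagents that add atoms: Eschenmoser's salt, C[N+](C)=C.[I-]
Why: Mannich aminomethylation at C3 of the pyranone, thermal loss of dimethylamine to the quinone-methide-like 3-methylidene-pyran-2,4-dione and its Friedel–Crafts-type conjugate capture by C8, the only free and strongly activated aromatic carbon of 11 (a carba-Betti-type three-component coupling), should give the methylene-bridged target without touching C3.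

**Compound list**

1 | 1-(2,4,6-trihydroxyphenyl)ethanone | CC(=O)c1c(O)cc(O)cc1O | starting material
2 | 1-[4-(allyloxy)-2,6-dihydroxyphenyl]ethanone | CC(=O)c1c(O)cc(OCC=C)cc1O | intermediate
3 | 1-[4-(allyloxy)-2,6-bis(benzyloxy)phenyl]ethanone | CC(=O)c1c(OCc2ccccc2)cc(OCC=C)cc1OCc1ccccc1 | intermediate
4 | 1-[3-allyl-2,6-bis(benzyloxy)-4-hydroxyphenyl]ethanone | CC(=O)c1c(OCc2ccccc2)cc(O)c(CC=C)c1OCc1ccccc1 | intermediate
5 | 2-[3-acetyl-2,4-bis(benzyloxy)-6-hydroxyphenyl]acetaldehyde (in equilibrium with its cyclic hemiacetal) | CC(=O)c1c(OCc2ccccc2)cc(O)c(CC=O)c1OCc1ccccc1 | intermediate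
6 | 1-[2,6-bis(benzyloxy)-4-hydroxy-3-(2-hydroxyethyl)phenyl]ethanone | CC(=O)c1c(OCc2ccccc2)cc(O)c(CCO)c1OCc1ccccc1 | intermediate
7 | 1-[2,6-bis(benzyloxy)-3-(2-hydroxyethyl)-4-(prop-1-en-2-yloxy)phenyl]ethanone | CC(=O)c1c(OCc2ccccc2)cc(OC(C)=C)c(CCO)c1OCc1ccccc1 | intermediate
8 | 2-[3-acetyl-2,4-bis(benzyloxy)-6-(prop-1-en-2-yloxy)phenyl]acetaldehyde | CC(=O)c1c(OCc2ccccc2)cc(OC(C)=C)c(CC=O)c1OCc1ccccc1 | intermediate
9 | 6-acetyl-5,7-bis(benzyloxy)-2,2-dimethylchroman-3-one | CC(=O)c1c(OCc2ccccc2)cc2OC(C)(C)C(=O)Cc2c1OCc1ccccc1 | intermediate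
10 | 1-[(3R)-5,7-bis(benzyloxy)-3-hydroxy-2,2-dimethylchroman-6-yl]ethanone | CC(=O)c1c(OCc2ccccc2)cc2OC(C)(C)[C@H](O)Cc2c1OCc1ccccc1 | intermediate
11 | 1-[(3R)-3,5,7-trihydroxy-2,2-dimethylchroman-6-yl]ethanone | CC(=O)c1c(O)cc2OC(C)(C)[C@H](O)Cc2c1O | intermediate
12 | methyl 3-oxopentanoate | CCC(=O)CC(=O)OC | starting material
13 | methyl 4-methyl-3,5-dioxoheptanoate | CCC(=O)C(C)C(=O)CC(=O)OC | intermediate
14 | 6-ethyl-4-hydroxy-5-methyl-2H-pyran-2-one | CCc1oc(=O)cc(O)c1C | intermediate
15 | 3-[(dimethylamino)methyl]-6-ethyl-4-hydroxy-5-methyl-2H-pyran-2-one | CCc1oc(=O)c(CN(C)C)c(O)c1C | intermediate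
16 | 6-ethyl-5-methyl-3-methylidene-2H-pyran-2,4(3H)-dione | CCC1=C(C)C(=O)C(=C)C(=O)O1 | intermediate
17 | 3-{[(3R)-6-acetyl-3,5,7-trihydroxy-2,2-dimethylchroman-8-yl]methyl}-6-ethyl-4-hydroxy-5-methyl-2H-pyran-2-one | CCc1oc(=O)c(Cc2c(O)c(C(C)=O)c(O)c3c2OC(C)(C)[C@H](O)C3)c(O)c1C | target

**Summary**

Total step count: 12. Longest linear sequence: 10 steps (steps 1 to 9, then step 12); the pyranone branch is steps 10 and 11.

Steps most likely to fail:

Step 7. Base-mediated aldol oligomerisation of the enolisable arylacetaldehyde may outrun the carbene cycle, or C–C bond formation at the alkyl-substituted enol ether may be too slow. The fallback sets out from 8 and comes back at 9. Treatment of 8 with Fe(acac)3 and PhSiH3 in EtOH at 60 °C should transfer a hydrogen atom to the isopropenyl CH2; the tertiary α-aryloxy radical should then close 6-exo onto the aldehyde carbon, and reduction of the alkoxy radical gives racemic 1-[5,7-bis(benzyloxy)-3-hydroxy-2,2-dimethylchroman-6-yl]ethanone F1. Dess–Martin oxidation of F1 (pyridine, CH2Cl2) then gives 9.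

Step 5. Slow transmetalation of the 1,1-disubstituted alkenyl pinacol boronate, protodeboronation or competing O-alkenylation of the primary alcohol may erode the coupling. The fallback sets out from 6 and comes back at 7. It reverses the roles of the partners in an Ullmann-type C–O coupling of the phenoxide of 6 with 2-bromopropene (CuI, N,N-dimethylglycine, Cs2CO3, 1,4-dioxane, 90 °C, sealed tube), which should give 7 directly.

Step 8. Facial discrimination between the quaternary C2 and the C4 methylene may be insufficient, or borane may also reduce the acetyl group. The fallback sets out from 9 and comes back at 10. Reduction with NaBH4 (MeOH/THF, −40 °C) should give racemic 1-[5,7-bis(benzyloxy)-3-hydroxy-2,2-dimethylchroman-6-yl]ethanone F2. Lipase-catalysed acetylation (Candida antarctica lipase B, vinyl acetate, MTBE, 40 °C) is expected by the Kazlauskas rule to acylate the (R)-enantiomer, giving (3R)-6-acetyl-5,7-bis(benzyloxy)-2,2-dimethylchroman-3-yl acetate F3. This is separated by chromatography from unreacted 1-[(3S)-5,7-bis(benzyloxy)-3-hydroxy-2,2-dimethylchroman-6-yl]ethanone F4. Methanolysis of F3 (K2CO3, MeOH) gives 10, and F4 can be returned to 9 by Dess–Martin oxidation.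

**Further compounds**

F1 | step 7 | racemic 1-[5,7-bis(benzyloxy)-3-hydroxy-2,2-dimethylchroman-6-yl]ethanone | CC(=O)c1c(OCc2ccccc2)cc2OC(C)(C)C(O)Cc2c1OCc1ccccc1
F0 | step 5 | none | none
F2 | step 8 | racemic 1-[5,7-bis(benzyloxy)-3-hydroxy-2,2-dimethylchroman-6-yl]ethanone | CC(=O)c1c(OCc2ccccc2)cc2OC(C)(C)C(O)Cc2c1OCc1ccccc1
F3 | step 8 | (3R)-6-acetyl-5,7-bis(benzyloxy)-2,2-dimethylchroman-3-yl acetate | CC(=O)c1c(OCc2ccccc2)cc2OC(C)(C)[C@H](OC(C)=O)Cc2c1OCc1ccccc1
F4 | step 8 | 1-[(3S)-5,7-bis(benzyloxy)-3-hydroxy-2,2-dimethylchroman-6-yl]ethanone | CC(=O)c1c(OCc2ccccc2)cc2OC(C)(C)[C@@H](O)Cc2c1OCc1ccccc1
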